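The 2,5-dihydrofuran ring of the target (O–C5–C6=C7–C8, fused to the cyclohexane ring at C5–C6) is the allylic isomer of a C5–C6 oxirane that carries the C7=C8 bond. The route therefore builds (3S,5R,6S,3'R,6'R)-lutein 5,6-epoxide from two C15 ylides and a C10 dialdehyde, and in the last step dilute acid shifts the oxygen from C6 to C8: the three-membered ring expands to the five-membered one, C6=C7 and the stereocentre C8 appear, and the chromophore is shortened. C3, C5 and C6 come from actinol and a Sharpless epoxidation, C3' and C6' from (R)-α-ionone and a CBS reduction; C8 is sorted by equilibration and separation.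

Key step: step 19

Remark: compounds 1, 8, 13, 15 and 16 are taken as commercial, carotenoid numbering is used for positions, and all polyene work is assumed under argon with exclusion of light and acid.

Step 1
Reactants: 1 (4R,6R)-4-hydroxy-2,2,6-trimethylcyclohexan-1-one (actinol)
Product: 2 (4R,6R)-4-[(tert-butyldimethylsilyl)oxy]-2,2,6-trimethylcyclohexan-1-one
Conditions: TBSCl, imidazole, DMF, rt
Reagents that add atoms: tert-butyldimethylsilyl chloride, C[Si](C)(Cl)C(C)(C)C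
Why: Imidazole-promoted O-silylation masks the secondary alcohol for the enolate chemistry that follows and touches no stereocentre.

Step 2
Reactants: 2 (4R,6R)-4-[(tert-butyldimethylsilyl)oxy]-2,2,6-trimethylcyclohexan-1-one
Product: 3 (4R)-4-[(tert-butyldimethylsilyl)oxy]-2,6,6-trimethylcyclohex-1-en-1-yl trifluoromethanesulfonate
Conditions: LiN(iPr)2, THF, −78 °C; PhNTf2, −78 °C to rt
Reagents that add atoms: N-phenyl-bis(trifluoromethanesulfonimide), O=S(=O)(N(c1ccccc1)S(=O)(=O)C(F)(F)F)C(F)(F)F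
Why: The ketone can enolize only toward C6 because C2 is quaternary, and O-sulfonylation of the lithium enolate gives the tetrasubstituted enol triflate (the C6 centre is removed on purpose, C4 is untouched).

Step 3
Reactants: 3 (4R)-4-[(tert-butyldimethylsilyl)oxy]-2,6,6-trimethylcyclohex-1-en-1-yl trifluoromethanesulfonate
Product: 4 methyl (4R)-4-[(tert-butyldimethylsilyl)oxy]-2,6,6-trimethylcyclohex-1-ene-1-carboxylate
Conditions: CO (1 atm), MeOH, Pd(OAc)2 (cat.), PPh3, Et3N, DMF, 60 °C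
Reagents that add atoms: carbon monoxide, [C-]#[O+]; methanol, CO
Why: Palladium-catalysed methoxycarbonylation of the enol triflate (oxidative addition, CO insertion, methanolysis) attaches the carbon that becomes C7.

Step 4
Reactants: 4 methyl (4R)-4-[(tert-butyldimethylsilyl)oxy]-2,6,6-trimethylcyclohex-1-ene-1-carboxylate
Product: 5 [(4R)-4-[(tert-butyldimethylsilyl)oxy]-2,6,6-trimethylcyclohex-1-en-1-yl]methanol
Conditions: iBu2AlH, CH2Cl2, −78 to 0 °C; aq. KNaC4H4O6
Reagents that add atoms: none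
Why: Hydride 1,2-reduction of the hindered conjugated ester gives the allylic alcohol needed to direct the epoxidation.

Step 5
Reactants: 5 [(4R)-4-[(tert-butyldimethylsilyl)oxy]-2,6,6-trimethylcyclohex-1-en-1-yl]methanol
Product: 6 [(1R,4S,6R)-4-[(tert-butyldimethylsilyl)oxy]-2,2,6-trimethyl-7-oxabicyclo[4.1.0]heptan-1-yl]methanol (oxirane trans to the silyloxy group)
Conditions: Ti(OiPr)4, D-(−)-diethyl tartrate, tBuOOH, 4 Å molecular sieves, CH2Cl2, −20 °C
Reagents that add atoms: tert-butyl hydroperoxide, CC(C)(C)OO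
Why: Sharpless asymmetric epoxidation, in which the titanium D-tartrate complex bound to the allylic alcohol delivers oxygen to the alkene face trans to the silyloxy group (reagent control over the weak ring bias) and so sets C5 (R) and C6 in one event.

Step 6
Reactants: 6 [(1R,4S,6R)-4-[(tert-butyldimethylsilyl)oxy]-2,2,6-trimethyl-7-oxabicyclo[4.1.0]heptan-1-yl]methanol
Product: 7 (1S,4S,6R)-4-[(tert-butyldimethylsilyl)oxy]-2,2,6-trimethyl-7-oxabicyclo[4.1.0]heptane-1-carbaldehyde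
Conditions: Dess–Martin periodinane, NaHCO3, CH2Cl2, 0 °C to rt
Reagents that add atoms: none
Why: Buffered Dess–Martin oxidation of the primary alcohol gives the non-enolizable epoxy aldehyde without opening the oxirane.

Step 7
Reactants: 7 (1S,4S,6R)-4-[(tert-butyldimethylsilyl)oxy]-2,2,6-trimethyl-7-oxabicyclo[4.1.0]heptane-1-carbaldehyde; 8 ethyl (2E)-4-(diethoxyphosphoryl)-3-methylbut-2-enoate
Product: 9 ethyl (2E,4E)-5-[(1S,4S,6R)-4-[(tert-butyldimethylsilyl)oxy]-2,2,6-trimethyl-7-oxabicyclo[4.1.0]heptan-1-yl]-3-methylpenta-2,4-dienoate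
Conditions: NaH, THF, 0 °C; then 7, 0 °C to rt
Reagents that add atoms: none
Why: Vinylogous Horner–Wadsworth–Emmons olefination forms the C7=C8 bond E-selectively and brings in the 9E trisubstituted alkene, the minor 9Z isomer being removed by chromatography.

Step 8
Reactants: 9 ethyl (2E,4E)-5-[(1S,4S,6R)-4-[(tert-butyldimethylsilyl)oxy]-2,2,6-trimethyl-7-oxabicyclo[4.1.0]heptan-1-yl]-3-methylpenta-2,4-dienoate
Product: 10 (2E,4E)-5-[(1S,4S,6R)-4-[(tert-butyldimethylsilyl)oxy]-2,2,6-trimethyl-7-oxabicyclo[4.1.0]heptan-1-yl]-3-methylpenta-2,4-dien-1-ol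
Conditions: iBu2AlH, CH2Cl2, −78 °C; aq. KNaC4H4O6
Reagents that add atoms: none
Why: Low-temperature 1,2-reduction of the dienoate gives the allylic alcohol and leaves the vinyl oxirane intact.

Step 9
Reactants: 10 (2E,4E)-5-[(1S,4S,6R)-4-[(tert-butyldimethylsilyl)oxy]-2,2,6-trimethyl-7-oxabicyclo[4.1.0]heptan-1-yl]-3-methylpenta-2,4-dien-1-ol
Product: 12 [(2E,4E)-5-[(1S,4S,6R)-4-[(tert-butyldimethylsilyl)oxy]-2,2,6-trimethyl-7-oxabicyclo[4.1.0]heptan-1-yl]-3-methylpenta-2,4-dien-1-yl]triphenylphosphonium bromide, via epoxy dienyl bromide 11 (not isolated)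
Conditions: CBr4, PPh3 (2.3 equiv), CH2Cl2, −20 °C to rt
Reagents that add atoms: carbon tetrabromide, BrC(Br)(Br)Br; triphenylphosphine, c1ccc(cc1)P(c1ccccc1)c1ccccc1
Why: Appel bromination of the primary allylic alcohol under neutral conditions and quaternization of the bromide by the excess phosphine give the Wittig salt without any acid that could open the oxirane.

Step 10
Reactants: 12 [(2E,4E)-5-[(1S,4S,6R)-4-[(tert-butyldimethylsilyl)oxy]-2,2,6-trimethyl-7-oxabicyclo[4.1.0]heptan-1-yl]-3-methylpenta-2,4-dien-1-yl]triphenylphosphonium bromide; 13 (2E,4E,6E)-2,7-dimethylocta-2,4,6-trienedial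
Product: 14 (2E,4E,6E,8E,10E,12E)-13-[(1S,4S,6R)-4-[(tert-butyldimethylsilyl)oxy]-2,2,6-trimethyl-7-oxabicyclo[4.1.0]heptan-1-yl]-2,7,11-trimethyltrideca-2,4,6,8,10,12-hexaenal
Conditions: NaOMe, MeOH/CH2Cl2, 0 °C to rt, 13 in excess (3 equiv); then heptane, 80 °C
Reagents that add atoms: none
Why: Wittig olefination of the semi-stabilized ylide with an excess of the symmetrical dialdehyde should stop at mono-condensation and forms C11=C12, whose Z isomer equilibrates thermally to E.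

Step 11
Reactants: 15 (R)-α-ionone, (3E)-4-[(1R)-2,6,6-trimethylcyclohex-2-en-1-yl]but-3-en-2-one; 16 triethyl phosphonoacetate
Product: 17 ethyl (2E,4E)-3-methyl-5-[(1R)-2,6,6-trimethylcyclohex-2-en-1-yl]penta-2,4-dienoate
Conditions: NaH, THF, 0 to 40 °C
Reagents that add atoms: none
Why: Horner–Wadsworth–Emmons olefination of the methyl ketone builds the 9'E alkene, and the weakly basic phosphonate anion should not enolize toward the bought C6' centre.

Step 12
Reactants: 17 ethyl (2E,4E)-3-methyl-5-[(1R)-2,6,6-trimethylcyclohex-2-en-1-yl]penta-2,4-dienoate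
Product: 18 ethyl (2E,4E)-3-methyl-5-[(1R)-2,6,6-trimethyl-4-oxocyclohex-2-en-1-yl]penta-2,4-dienoate
Conditions: tBuOOH (70% aq.), dirhodium tetracaprolactamate Rh2(C6H10NO)4 (1 mol %), ClCH2CH2Cl, 40 °C
Reagents that add atoms: tert-butyl hydroperoxide, CC(C)(C)OO
Why: Rhodium-catalysed allylic oxidation (hydrogen abstraction by tert-butylperoxyl radicals) turns the ring methylene C3' next to the trisubstituted alkene into the enone, and the base-free medium protects the now vinylogously acidic C6'–H.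

Step 13
Reactants: 18 ethyl (2E,4E)-3-methyl-5-[(1R)-2,6,6-trimethyl-4-oxocyclohex-2-en-1-yl]penta-2,4-dienoate
Product: 19 ethyl (2E,4E)-5-[(1R,4R)-4-hydroxy-2,6,6-trimethylcyclohex-2-en-1-yl]-3-methylpenta-2,4-dienoate
Conditions: (S)-2-methyl-CBS-oxazaborolidine (20 mol %), catecholborane, toluene, −78 °C
Reagents that add atoms: none
Why: Corey–Bakshi–Shibata reduction, in which the (S)-oxazaborolidine takes the alkenyl flank of the ketone as the large group and delivers hydride to give the 3'R alcohol, trans to the C6' side chain (catalyst control).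

Step 14
Reactants: 19 ethyl (2E,4E)-5-[(1R,4R)-4-hydroxy-2,6,6-trimethylcyclohex-2-en-1-yl]-3-methylpenta-2,4-dienoate
Product: 20 ethyl (2E,4E)-5-[(1R,4R)-4-[(tert-butyldimethylsilyl)oxy]-2,6,6-trimethylcyclohex-2-en-1-yl]-3-methylpenta-2,4-dienoate
Conditions: TBSCl, imidazole, DMF, rt
Reagents that add atoms: tert-butyldimethylsilyl chloride, C[Si](C)(Cl)C(C)(C)C
Why: O-silylation protects the allylic alcohol, so that only the primary alcohol made next is converted into the bromide.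

Step 15
Reactants: 20 ethyl (2E,4E)-5-[(1R,4R)-4-[(tert-butyldimethylsilyl)oxy]-2,6,6-trimethylcyclohex-2-en-1-yl]-3-methylpenta-2,4-dienoate
Product: 21 (2E,4E)-5-[(1R,4R)-4-[(tert-butyldimethylsilyl)oxy]-2,6,6-trimethylcyclohex-2-en-1-yl]-3-methylpenta-2,4-dien-1-ol
Conditions: iBu2AlH, CH2Cl2, −78 °C; aq. KNaC4H4O6
Reagents that add atoms: none
Why: Hydride 1,2-reduction of the dienoate gives the primary allylic alcohol.

Step 16
Reactants: 21 (2E,4E)-5-[(1R,4R)-4-[(tert-butyldimethylsilyl)oxy]-2,6,6-trimethylcyclohex-2-en-1-yl]-3-methylpenta-2,4-dien-1-ol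
Product: 23 [(2E,4E)-5-[(1R,4R)-4-[(tert-butyldimethylsilyl)oxy]-2,6,6-trimethylcyclohex-2-en-1-yl]-3-methylpenta-2,4-dien-1-yl]triphenylphosphonium bromide, via silyloxy dienyl bromide 22 (not isolated)
Conditions: CBr4, PPh3 (2.3 equiv), CH2Cl2, −20 °C to rt
Reagents that add atoms: carbon tetrabromide, BrC(Br)(Br)Br; triphenylphosphine, c1ccc(cc1)P(c1ccccc1)c1ccccc1
Why: Appel bromination and in situ quaternization give the ε-end Wittig salt without acid, which the allylic C3' oxygen would not tolerate.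

Step 17
Reactants: 14 (2E,4E,6E,8E,10E,12E)-13-[(1S,4S,6R)-4-[(tert-butyldimethylsilyl)oxy]-2,2,6-trimethyl-7-oxabicyclo[4.1.0]heptan-1-yl]-2,7,11-trimethyltrideca-2,4,6,8,10,12-hexaenal; 23 [(2E,4E)-5-[(1R,4R)-4-[(tert-butyldimethylsilyl)oxy]-2,6,6-trimethylcyclohex-2-en-1-yl]-3-methylpenta-2,4-dien-1-yl]triphenylphosphonium bromide
Product: 24 (3S,5R,6S,3'R,6'R)-3,3'-bis[(tert-butyldimethylsilyl)oxy]-5,6-epoxy-5,6-dihydro-β,ε-carotene
Conditions: NaOMe, MeOH/CH2Cl2, 0 °C to rt; then heptane, 80 °C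
Reagents that add atoms: none
Why: Wittig olefination joins the two halves at C11'=C12' under basic conditions that the oxirane tolerates, and the Z isomer equilibrates thermally to the all-E polyene.

Step 18
Reactants: 24 (3S,5R,6S,3'R,6'R)-3,3'-bis[(tert-butyldimethylsilyl)oxy]-5,6-epoxy-5,6-dihydro-β,ε-carotene
Product: 25 (3S,5R,6S,3'R,6'R)-5,6-epoxy-5,6-dihydro-β,ε-carotene-3,3'-diol (lutein 5,6-epoxide)
Conditions: Bu4NF, THF, rt
Reagents that add atoms: none
Why: Fluoride desilylation frees both alcohols under basic conditions, so that the acid-labile oxirane and the allylic C3' oxygen survive.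

Step 19
Reactants: 25 (3S,5R,6S,3'R,6'R)-5,6-epoxy-5,6-dihydro-β,ε-carotene-3,3'-diol
Product: 26 (3S,5R,8S,3'R,6'R)-5,8-epoxy-5,8-dihydro-β,ε-carotene-3,3'-diol
Conditions: HCl (ca. 0.01 M) in Et2O, 0 °C, minutes; aq. NaHCO3; chromatography
Reagents that add atoms: none
Why: Protonation of the oxirane oxygen and heterolysis of the C6–O bond, which is tertiary and conjugated with the whole polyene, should give a delocalized polyenyl cation in which the C5–O bond is kept; the C5 hydroxyl then adds to C8 and loss of the proton leaves the 2,5-dihydrofuran with the new C6=C7 bond. The closest known reaction type is the acid-catalysed epoxide–furanoid (vinyl oxirane to 2,5-dihydrofuran) rearrangement of carotenoid 5,6-epoxides. The ring O–C5–C6=C7–C8 closes by 5-endo attack of the tethered oxygen on the terminus of the allyl-type cation, so the three-membered ring grows by two atoms through a 1,3-shift of oxygen from C6 to C8. C3, C5, C3' and C6' are not touched (5R is carried over because C5–O never breaks), and the only new stereocentre is C8, whose configuration is fixed by the face of the planar C8 terminus that the oxygen reaches. A concerted or metal-templated suprafacial shift from the 7E alkene would put C9 trans to the C5 methyl (8R only), so the ionic, reversible manifold is chosen on purpose, because it is the one that can deliver 8S; the C5 methyl and the C4 methylene flank the two faces about equally, so the substrate secures no strong bias. The step therefore needs C8 selectivity that it can only get by equilibration and separation: both C8 epimers are expected, they interconvert under the same acid, the 8S compound is isolated by chromatography, and the short contact with very dilute acid at 0 °C is what spares the allylic C3' alcohol.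

Compound list
1 | (4R,6R)-4-hydroxy-2,2,6-trimethylcyclohexan-1-one (actinol) | C[C@@H]1C[C@@H](O)CC(C)(C)C1=O | starting material
2 | (4R,6R)-4-[(tert-butyldimethylsilyl)oxy]-2,2,6-trimethylcyclohexan-1-one | C[C@@H]1C[C@@H](O[Si](C)(C)C(C)(C)C)CC(C)(C)C1=O | intermediate
3 | (4R)-4-[(tert-butyldimethylsilyl)oxy]-2,6,6-trimethylcyclohex-1-en-1-yl trifluoromethanesulfonate | CC1=C(OS(=O)(=O)C(F)(F)F)C(C)(C)C[C@H](O[Si](C)(C)C(C)(C)C)C1 | intermediate
4 | methyl (4R)-4-[(tert-butyldimethylsilyl)oxy]-2,6,6-trimethylcyclohex-1-ene-1-carboxylate | CC1=C(C(=O)OC)C(C)(C)C[C@H](O[Si](C)(C)C(C)(C)C)C1 | intermediate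
5 | [(4R)-4-[(tert-butyldimethylsilyl)oxy]-2,6,6-trimethylcyclohex-1-en-1-yl]methanol | CC1=C(CO)C(C)(C)C[C@H](O[Si](C)(C)C(C)(C)C)C1 | intermediate
6 | [(1R,4S,6R)-4-[(tert-butyldimethylsilyl)oxy]-2,2,6-trimethyl-7-oxabicyclo[4.1.0]heptan-1-yl]methanol | C[C@@]12C[C@@H](O[Si](C)(C)C(C)(C)C)CC(C)(C)[C@]1(CO)O2 | intermediate
7 | (1S,4S,6R)-4-[(tert-butyldimethylsilyl)oxy]-2,2,6-trimethyl-7-oxabicyclo[4.1.0]heptane-1-carbaldehyde | C[C@@]12C[C@@H](O[Si](C)(C)C(C)(C)C)CC(C)(C)[C@]1(C=O)O2 | intermediate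
8 | ethyl (2E)-4-(diethoxyphosphoryl)-3-methylbut-2-enoate | CCOC(=O)/C=C(\C)CP(=O)(OCC)OCC | starting material
9 | ethyl (2E,4E)-5-[(1S,4S,6R)-4-[(tert-butyldimethylsilyl)oxy]-2,2,6-trimethyl-7-oxabicyclo[4.1.0]heptan-1-yl]-3-methylpenta-2,4-dienoate | C[C@@]12C[C@@H](O[Si](C)(C)C(C)(C)C)CC(C)(C)[C@]1(/C=C/C(C)=C/C(=O)OCC)O2 | intermediate
10 | (2E,4E)-5-[(1S,4S,6R)-4-[(tert-butyldimethylsilyl)oxy]-2,2,6-trimethyl-7-oxabicyclo[4.1.0]heptan-1-yl]-3-methylpenta-2,4-dien-1-ol | C[C@@]12C[C@@H](O[Si](C)(C)C(C)(C)C)CC(C)(C)[C@]1(/C=C/C(C)=C/CO)O2 | intermediate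
11 | (1S,4S,6R)-1-[(1E,3E)-5-bromo-3-methylpenta-1,3-dien-1-yl]-4-[(tert-butyldimethylsilyl)oxy]-2,2,6-trimethyl-7-oxabicyclo[4.1.0]heptane (not isolated) | C[C@@]12C[C@@H](O[Si](C)(C)C(C)(C)C)CC(C)(C)[C@]1(/C=C/C(C)=C/CBr)O2 | intermediate
12 | [(2E,4E)-5-[(1S,4S,6R)-4-[(tert-butyldimethylsilyl)oxy]-2,2,6-trimethyl-7-oxabicyclo[4.1.0]heptan-1-yl]-3-methylpenta-2,4-dien-1-yl]triphenylphosphonium bromide | C[C@@]12C[C@@H](O[Si](C)(C)C(C)(C)C)CC(C)(C)[C@]1(/C=C/C(C)=C/C[P+](c3ccccc3)(c3ccccc3)c3ccccc3)O2.[Br-] | intermediate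
13 | (2E,4E,6E)-2,7-dimethylocta-2,4,6-trienedial | O=C/C(C)=C/C=C/C=C(C)/C=O | starting material
14 | (2E,4E,6E,8E,10E,12E)-13-[(1S,4S,6R)-4-[(tert-butyldimethylsilyl)oxy]-2,2,6-trimethyl-7-oxabicyclo[4.1.0]heptan-1-yl]-2,7,11-trimethyltrideca-2,4,6,8,10,12-hexaenal | C[C@@]12C[C@@H](O[Si](C)(C)C(C)(C)C)CC(C)(C)[C@]1(/C=C/C(C)=C/C=C/C(C)=C/C=C/C=C(C)/C=O)O2 | intermediate
15 | (R)-α-ionone, (3E)-4-[(1R)-2,6,6-trimethylcyclohex-2-en-1-yl]but-3-en-2-one | CC1=CCCC(C)(C)[C@H]1/C=C/C(C)=O | starting material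
16 | triethyl phosphonoacetate | CCOC(=O)CP(=O)(OCC)OCC | starting material
17 | ethyl (2E,4E)-3-methyl-5-[(1R)-2,6,6-trimethylcyclohex-2-en-1-yl]penta-2,4-dienoate | CC1=CCCC(C)(C)[C@H]1/C=C/C(C)=C/C(=O)OCC | intermediate
18 | ethyl (2E,4E)-3-methyl-5-[(1R)-2,6,6-trimethyl-4-oxocyclohex-2-en-1-yl]penta-2,4-dienoate | CC1=CC(=O)CC(C)(C)[C@H]1/C=C/C(C)=C/C(=O)OCC | intermediate
19 | ethyl (2E,4E)-5-[(1R,4R)-4-hydroxy-2,6,6-trimethylcyclohex-2-en-1-yl]-3-methylpenta-2,4-dienoate | CC1=C[C@H](O)CC(C)(C)[C@H]1/C=C/C(C)=C/C(=O)OCC | intermediate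
20 | ethyl (2E,4E)-5-[(1R,4R)-4-[(tert-butyldimethylsilyl)oxy]-2,6,6-trimethylcyclohex-2-en-1-yl]-3-methylpenta-2,4-dienoate | CC1=C[C@H](O[Si](C)(C)C(C)(C)C)CC(C)(C)[C@H]1/C=C/C(C)=C/C(=O)OCC | intermediate
21 | (2E,4E)-5-[(1R,4R)-4-[(tert-butyldimethylsilyl)oxy]-2,6,6-trimethylcyclohex-2-en-1-yl]-3-methylpenta-2,4-dien-1-ol | CC1=C[C@H](O[Si](C)(C)C(C)(C)C)CC(C)(C)[C@H]1/C=C/C(C)=C/CO | intermediate
22 | [(1R,4R)-4-[(1E,3E)-5-bromo-3-methylpenta-1,3-dien-1-yl]-3,5,5-trimethylcyclohex-2-en-1-yl]oxy(tert-butyl)dimethylsilane (not isolated) | CC1=C[C@H](O[Si](C)(C)C(C)(C)C)CC(C)(C)[C@H]1/C=C/C(C)=C/CBr | intermediate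
23 | [(2E,4E)-5-[(1R,4R)-4-[(tert-butyldimethylsilyl)oxy]-2,6,6-trimethylcyclohex-2-en-1-yl]-3-methylpenta-2,4-dien-1-yl]triphenylphosphonium bromide | CC1=C[C@H](O[Si](C)(C)C(C)(C)C)CC(C)(C)[C@H]1/C=C/C(C)=C/C[P+](c2ccccc2)(c2ccccc2)c2ccccc2.[Br-] | intermediate
24 | (3S,5R,6S,3'R,6'R)-3,3'-bis[(tert-butyldimethylsilyl)oxy]-5,6-epoxy-5,6-dihydro-β,ε-carotene | C[C@@]12C[C@@H](O[Si](C)(C)C(C)(C)C)CC(C)(C)[C@]1(/C=C/C(C)=C/C=C/C(C)=C/C=C/C=C(C)/C=C/C=C(C)/C=C/[C@H]3C(C)=C[C@H](O[Si](C)(C)C(C)(C)C)CC3(C)C)O2 | intermediate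
25 | (3S,5R,6S,3'R,6'R)-5,6-epoxy-5,6-dihydro-β,ε-carotene-3,3'-diol (lutein 5,6-epoxide) | C[C@@]12C[C@@H](O)CC(C)(C)[C@]1(/C=C/C(C)=C/C=C/C(C)=C/C=C/C=C(C)/C=C/C=C(C)/C=C/[C@H]3C(C)=C[C@H](O)CC3(C)C)O2 | intermediate
26 | (3S,5R,8S,3'R,6'R)-5,8-epoxy-5,8-dihydro-β,ε-carotene-3,3'-diol | CC1=C[C@H](O)CC(C)(C)[C@H]1/C=C/C(C)=C/C=C/C(C)=C/C=C/C=C(C)/C=C/C=C(\C)[C@@H]1C=C2C(C)(C)C[C@H](O)C[C@@]2(C)O1 | target

Total step count: 19. Longest linear sequence: 13 steps (steps 1 to 10, then 17, 18 and 19).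

Steps most likely to fail

Step 19. What may go wrong is low facial discrimination in the ring closure at C8, together with acid-induced ionization of the allylic C3' hydroxyl of the ε ring. The fallback moves the ring expansion to the C25 stage, where no allylic alcohol is present and the unwanted C8 configuration can be re-equilibrated before the ε fragment is spent. It sets out from 14: the same dilute acid (or a catalytic amount of pyridinium p-toluenesulfonate in CH2Cl2) should convert the epoxy aldehyde into the 8S furanoid C25 aldehyde F1, which is separated from material of the other C8 configuration (returned to the acid). F1 is joined with the ylide from 23 (NaOMe, MeOH/CH2Cl2) to give the bis-silyl ether of the target F2, and Bu4NF in THF removes both silyl groups, so the fallback comes back to the route at 26.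

Step 13. What may go wrong is insufficient facial control in the hydride transfer, if the ring conformation opposes the catalyst, and erosion at C6' through enolization of the vinylogous ketone. The fallback corrects the centre instead of controlling it. It sets out from 18: Luche reduction (NaBH4, CeCl3·7H2O, MeOH, −78 °C) gives both C3' epimers, and the cis epimer, ethyl (2E,4E)-5-[(1R,4S)-4-hydroxy-2,6,6-trimethylcyclohex-2-en-1-yl]-3-methylpenta-2,4-dienoate F3, is separated. Mitsunobu inversion (4-nitrobenzoic acid, PPh3, diisopropyl azodicarboxylate, THF, 0 °C) gives the 3'R 4-nitrobenzoate F4, and ethanolysis (K2CO3, EtOH) comes back to the route at 19.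

Step 10. What may go wrong is base-induced opening of the oxirane through the extended ylide (the carbanion is conjugated with C7=C8 next to the C6–O bond) and double condensation on the dialdehyde; halide attack on the oxirane during the salt formation of step 9 belongs to the same weakness. The fallback reverses the polarity, so that the epoxy fragment is the electrophile. It sets out from 10 and uses 13 and 23: MnO2 in CH2Cl2 oxidizes 10 to the epoxy dienal F5. The ylide from 23 is condensed with an excess of 13 (NaOMe, MeOH/CH2Cl2) to the ε-end C25 aldehyde F6, which is reduced (NaBH4, EtOH, 0 °C) to the C25 alcohol F7 and converted by CBr4 and PPh3 through the C25 bromide F8 into the C25 phosphonium bromide F9. Wittig reaction of F9 with F5 (NaOMe, MeOH/CH2Cl2) gives 24, where the fallback comes back to the route.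

Further compounds
F1 | step 19 | (2E,4E,6E,8E,10E)-11-[(2S,6S,7aR)-6-[(tert-butyldimethylsilyl)oxy]-4,4,7a-trimethyl-2,4,5,6,7,7a-hexahydro-1-benzofuran-2-yl]-2,7-dimethyldodeca-2,4,6,8,10-pentaenal | O=C/C(C)=C/C=C/C=C(C)/C=C/C=C(\C)[C@@H]1C=C2C(C)(C)C[C@H](O[Si](C)(C)C(C)(C)C)C[C@@]2(C)O1
F2 | step 19 | (3S,5R,8S,3'R,6'R)-3,3'-bis[(tert-butyldimethylsilyl)oxy]-5,8-epoxy-5,8-dihydro-β,ε-carotene | CC1=C[C@H](O[Si](C)(C)C(C)(C)C)CC(C)(C)[C@H]1/C=C/C(C)=C/C=C/C(C)=C/C=C/C=C(C)/C=C/C=C(\C)[C@@H]1C=C2C(C)(C)C[C@H](O[Si](C)(C)C(C)(C)C)C[C@@]2(C)O1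
F3 | step 13 | ethyl (2E,4E)-5-[(1R,4S)-4-hydroxy-2,6,6-trimethylcyclohex-2-en-1-yl]-3-methylpenta-2,4-dienoate | CC1=C[C@@H](O)CC(C)(C)[C@H]1/C=C/C(C)=C/C(=O)OCC
F4 | step 13 | (1R,4R)-4-[(1E,3E)-5-ethoxy-3-methyl-5-oxopenta-1,3-dien-1-yl]-3,5,5-trimethylcyclohex-2-en-1-yl 4-nitrobenzoate | CC1=C[C@H](OC(=O)c2ccc(cc2)[N+](=O)[O-])CC(C)(C)[C@H]1/C=C/C(C)=C/C(=O)OCC
F5 | step 10 | (2E,4E)-5-[(1S,4S,6R)-4-[(tert-butyldimethylsilyl)oxy]-2,2,6-trimethyl-7-oxabicyclo[4.1.0]heptan-1-yl]-3-methylpenta-2,4-dienal | C[C@@]12C[C@@H](O[Si](C)(C)C(C)(C)C)CC(C)(C)[C@]1(/C=C/C(C)=C/C=O)O2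
F6 | step 10 | (2E,4E,6E,8E,10E,12E)-13-[(1R,4R)-4-[(tert-butyldimethylsilyl)oxy]-2,6,6-trimethylcyclohex-2-en-1-yl]-2,7,11-trimethyltrideca-2,4,6,8,10,12-hexaenal | CC1=C[C@H](O[Si](C)(C)C(C)(C)C)CC(C)(C)[C@H]1/C=C/C(C)=C/C=C/C(C)=C/C=C/C=C(C)/C=O
F7 | step 10 | (2E,4E,6E,8E,10E,12E)-13-[(1R,4R)-4-[(tert-butyldimethylsilyl)oxy]-2,6,6-trimethylcyclohex-2-en-1-yl]-2,7,11-trimethyltrideca-2,4,6,8,10,12-hexaen-1-ol | CC1=C[C@H](O[Si](C)(C)C(C)(C)C)CC(C)(C)[C@H]1/C=C/C(C)=C/C=C/C(C)=C/C=C/C=C(C)/CO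
F8 | step 10 | [(1R,4R)-4-[(1E,3E,5E,7E,9E,11E)-13-bromo-3,7,12-trimethyltrideca-1,3,5,7,9,11-hexaen-1-yl]-3,5,5-trimethylcyclohex-2-en-1-yl]oxy(tert-butyl)dimethylsilane (not isolated) | CC1=C[C@H](O[Si](C)(C)C(C)(C)C)CC(C)(C)[C@H]1/C=C/C(C)=C/C=C/C(C)=C/C=C/C=C(C)/CBr
F9 | step 10 | [(2E,4E,6E,8E,10E,12E)-13-[(1R,4R)-4-[(tert-butyldimethylsilyl)oxy]-2,6,6-trimethylcyclohex-2-en-1-yl]-2,7,11-trimethyltrideca-2,4,6,8,10,12-hexaen-1-yl]triphenylphosphonium bromide | CC1=C[C@H](O[Si](C)(C)C(C)(C)C)CC(C)(C)[C@H]1/C=C/C(C)=C/C=C/C(C)=C/C=C/C=C(C)/C[P+](c2ccccc2)(c2ccccc2)c2ccccc2.[Br-]
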